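Readings and results stem from a simulated flask with made-up constants, and the scatter is random.

A starting complex trades its ligands one at a time for an incoming ligand. Each exchange frees a leaving ligand, which is slowly carried off, while a protic impurity quenches some of the complex.

in all of them: starting complex 0.25 M

|  | incoming ligand | protic impurity | remark | time |
|---|---|---|---|---|
| south-west | 0.54 M | 0.025 M | run made earlier |  |
| north-east | 0.82 M | 0.025 M | run made earlier |  |
| winter | 0.625 M | 0.0250 M |  | 80 min |
| autumn | 1.00 M | 0.0250 M |  | 80 min |

| run | time / min | complex with one exchanged / % | complex with two exchanged / % | starting complex / % |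
|---|---|---|---|---|
| south-west | 8.00 | 35 | 22 | 32 |
| south-west | 20.0 | 35 | 27 | 23 |
| south-west | 40.0 | 29 | 34 | 17 |
| south-west | 60.0 | 27 | 39 | 10 |
| north-east | 5.00 | 35 | 27 | 25 |
| north-east | 10.0 | 30 | 29 | 23 |
| north-east | 25.0 | 31 | 36 | 12 |
| north-east | 60.0 | 16 | 42 | 6 |

(readings scatter by 1.5 percentage points)

- the numbers in the tables scatter by 1.5 percentage points (one standard deviation)
- reactions considered so far: leaving ligand -> by-product carried off; complex with two exchanged + incoming ligand <-> leaving ligand + complex with three exchanged; complex with one exchanged + incoming ligand <-> leaving ligand + complex with two exchanged; starting complex + incoming ligand <-> leaving ligand + complex with one exchanged; protic impurity + starting complex -> quenched substrate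

- which of these holds the largest part of the starting complex at the end of winter (complex with two exchanged / complex with three exchanged / complex with one exchanged / starting complex)
- which of these holds the largest part of the starting complex at the end of autumn (complex with two exchanged / complex with three exchanged / complex with one exchanged / starting complex)
- final complex with one exchanged in autumn, as a percentage of the starting complex charged

Watch the rate, as the fraction lost per minute. My carried quantity is the clearing rate: the mean fraction of the complex with one exchanged lost per minute between two late readings, an empirical slope and not the rate constant of any step. In the south-west run, readings from 20.0 min to 60.0 min give 0.00649 min⁻¹. In the north-east run, from 25.0 min to 60.0 min, it is 0.0189 min⁻¹, faster by a factor of 2.91 for a factor of 1.52 in incoming ligand. That reads as an order of 2.56, with the scatter of the readings in it. The opening rate is far higher: the starting complex of the north-east run, quench included, falls at 0.277 min⁻¹ over its first 5.00 min, a factor of 14.7 above the later clearing.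

Carried to autumn, the clearing rate becomes 0.0314 min⁻¹. Starting from a peak reading of 35% and running from 25.0 min to 80 min, my estimate for the complex with one exchanged is 6.22%.

The forecast sees the complex “held back by released ligand” and gives complex with two exchanged for winter, complex with three exchanged for autumn and 9.5%, higher than my figure.

The flask gives complex with two exchanged for winter, complex with three exchanged for autumn and 7.85%, so the forecast held.

    leaving ligand → by-product carried off (k = 0.0730 min⁻¹)
    complex with two exchanged + incoming ligand ⇌ leaving ligand + complex with three exchanged (K = 0.0840, k = 1.00 M⁻¹ min⁻¹)
    complex with one exchanged + incoming ligand ⇌ leaving ligand + complex with two exchanged (K = 0.290, k = 1.20 M⁻¹ min⁻¹)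
    starting complex + incoming ligand ⇌ leaving ligand + complex with one exchanged (K = 0.480, k = 1.80 M⁻¹ min⁻¹)
    protic impurity + starting complex → quenched substrate (k = 2.40 M⁻¹ min⁻¹)

In autumn the clearing rate from 40.0 min to 80.0 min comes to 0.0205 min⁻¹, less than the 0.0314 min⁻¹ carried over, and the flask ends above my 6.22%. The neighbouring flask is autumn with 0.25 M of incoming ligand. Reckoned from the south-west run, its clearing rate drops to 9.04 × 10⁻⁴ min⁻¹, and the same peak over the same span keeps 33.3%. That flask ends with 33.5% of complex with one exchanged.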